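1. Hold on to one sum: target plus starting material. At the last readings it stands at 99.2% in theta, 98.4% in beta and 100% in zeta. One curve per run therefore tells you the conversion.

| flask | starting material | second substrate | coupling partner | free catalyst | temperature | remark | time |
|---|---|---|---|---|---|---|---|
| theta | 0.10 M | 2 equiv | 0.60 equiv | 0.1 mol% | 15 °C | run made earlier |  |
| beta | 0.10 M | 2 equiv | 0.90 equiv | 0.1 mol% | 40 °C | run made earlier |  |
| zeta | 0.10 M | 1 equiv | 1.2 equiv | 0.1 mol% | 15 °C | run made earlier |  |
| midnight | 0.10 M | 2.00 equiv | 1.20 equiv | 0.1 mol% | 20 °C |  | 6.0 h |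
| winter | 0.10 M | 2.00 equiv | 1.20 equiv | 0.1 mol% | 40 °C |  | 6.0 h |
| autumn | 0.10 M | 2.00 equiv | 1.20 equiv | 0.1 mol% | 60 °C |  | 6.0 h |

- theta (time / h: target / %, starting material / %): 0.500: 0.6, 99.3; 1.00: 1.7, 98.1; 1.50: 2.6, 96.8; 2.50: 4.2, 95.5; 4.00: 5.7, 93.0; 8.00: 11.5, 87.7
- beta (time / h: target / %, starting material / %): 0.200: 2.7, 96.6; 0.333: 3.8, 95.8; 0.500: 6.0, 93.4; 1.00: 12.8, 87.9; 1.33: 15.3, 84.5; 3.00: 28.5, 69.9
- zeta (time / h: target / %, starting material / %): 0.500: 1.9, 97.7; 1.00: 3.9, 97.0; 2.00: 6.5, 93.2; 4.00: 12.8, 86.9; 8.00: 23.7, 76.4

(standard deviation of a reading: 0.5 percentage points)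

- steps that have been proposed: coupling partner + free catalyst + target -> free catalyst + over-reaction product; starting material + free catalyst <-> catalyst intermediate A; coupling partner + catalyst intermediate B -> free catalyst + second product; coupling partner + catalyst intermediate A -> free catalyst + target; second substrate + free catalyst <-> catalyst intermediate B

- the flask with the highest amount of target, in percent of the starting material charged ("all alike" if they lie within 1.5 percentage points) (midnight / winter / autumn / all alike)
- final target, as a percentage of the starting material charged, in midnight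
- final target, as a percentage of the starting material charged, in winter
- final target, as a percentage of the starting material charged, in autumn

2. Now freeze something. Suppose the catalyst keeps a fixed form through a run, so that target forms at κ times the coupling partner left (pseudo-first-order in coupling partner). Then b, the share of the partner's charge not yet turned into target, falls as exp(−κt).

3. Theta's last reading gives κ = 0.0266 h⁻¹ at 15 °C. Zeta, with twice the partner and half the second substrate, gives 0.0275 h⁻¹, close to theta. Beta gives 0.127 h⁻¹ at 40 °C.

4. Draw a straight line of ln κ against temperature. My partner rate constant at 20 °C, κ, is 0.0364 h⁻¹. Beyond the runs, at 60 °C, the line gives 0.443 h⁻¹.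

5. Turn the question round. "All alike" needs winter and autumn to end with nearly equal target. At 6.0 h I get b = 46.7% in winter and 7.01% in autumn. Scaled by the charge, winter reaches 64.0% target. Autumn's reckoned figure overruns the starting material charged, the limiting reagent here, so I cap it at that charge. The gap is then 36 percentage points, far beyond the margin. So I expect autumn to lead.

6. My target figure for midnight is 23.5%. Uncapped, autumn's is 112%, above the starting material charged, so that figure fails as a yield.

7. The forecast says autumn, with 23% (19% to 27%) for midnight, 50% (43% to 56%) for winter and 70% (54% to 80%) for autumn. Its winter figure stands below mine. Its words: “Autumn should still lead, though its uncertainty is largest.”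

8. The flasks give 22.1% in midnight, 51.9% in winter and 65.4% in autumn, so autumn leads.

    coupling partner + free catalyst + target → free catalyst + over-reaction product (k = 572 L² mol⁻² min⁻¹, Ea = 39.0 kJ mol⁻¹)
    starting material + free catalyst ⇌ catalyst intermediate A (K = 136 L mol⁻¹, k = 674 L mol⁻¹ min⁻¹, Ea = 49.0 kJ mol⁻¹, ΔH = −34.0 kJ mol⁻¹)
    coupling partner + catalyst intermediate B → free catalyst + second product (k = 555 L mol⁻¹ min⁻¹, Ea = 55.0 kJ mol⁻¹)
    coupling partner + catalyst intermediate A → free catalyst + target (k = 99.6 L mol⁻¹ min⁻¹, Ea = 48.0 kJ mol⁻¹)
    second substrate + free catalyst ⇌ catalyst intermediate B (K = 4.10 L mol⁻¹, k = 265 L mol⁻¹ min⁻¹, Ea = 37.0 kJ mol⁻¹, ΔH = −29.0 kJ mol⁻¹)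
    (constants at 60 °C)

In midnight the binding of starting material relaxes, both ways together, with a half-life of 0.146 min at 6.00 h. The half-life of starting material by the forward binding step alone is 15 h at 2.66 h. Catalyst intermediate A holds 69.9% of the catalyst at 3.00 h and 70.8% at 6.00 h. Watch the partner: midnight keeps 63% of its charge at 6.00 h. Averaged over that time, its decay runs 2.15 times my κ at 20 °C, with 0.0220 M of second product beside the target.

Midnight read at 25 h is the next case: that multiple and κ give 14.1% of the partner's charge left. The computed flask holds 14% of that charge, with 51.4% target.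

(Readings and results stem from a simulated flask with constants of no real substance; noise was put on by code.)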